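**Plan**

- Retrosynthesis: the C2=C3 alkene of the target (ring numbered C1 = ketone, C2=C3, C4–OH, C5–OH, C6(OH)–chain) is hidden by a retro-Diels–Alder cut, i.e. two temporary C–C bonds from C2 and C3 to cyclopentadiene. The cis C5/C6 diol goes back to a C5=C6 alkene and the C4 carbinol to a ketone.
- Enabling feature: C1 and C4 are para oxygens on a six-membered carbocycle and C2=C3 is an unsubstituted enone alkene, so the ring is a 2-alkyl-1,4-benzoquinone. It is cut further at the ring–chain bond C6–C1' and at C11'–C12' of the side chain.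
- Forward: the C21 chain is built by acetylide alkylation and joined to the arene by aryllithium alkylation; oxidation gives the quinone. Its C2=C3 bond closes the temporary norbornene ring with cyclopentadiene; C4, C5 and C6 are functionalised on the folded tricycle, and cycloreversion releases the six-membered ring.
- Stereochemistry: a chiral oxazaborolidinium catalyst decides which face of the quinone carries the bicycle. Hydride (C4) and OsO4 (C5, C6) then both enter from the open convex face, giving 4S,5R,6R. The 12'Z alkene comes from Lindlar semihydrogenation of an alkyne that is carried through the oxidations.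
- Labels: ring carbons keep the target numbers in every intermediate; chain carbons are C1' (on C6) to C21'; the cyclopentadiene carbons are Ca (bonded to C2), Cb=Cc, Cd (bonded to C3) and Ce (CH2 bridge).

Key step: step 4

Assumption 1: cyclopentadiene is counted as a commercial starting material; it is distilled from its commercial dimer directly before use.

Assumption 2: the antipode of the catalyst is chosen from the α-C–H···O binding model with boron on the C4 oxygen, which points to the (S)-diphenylprolinol-derived catalyst; if the adduct proved to have the opposite sense, the (R)-catalyst would be used with nothing else changed.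

**Step 1**
Reactants: 1 dec-1-yne; 2 1,11-dibromoundecane
Product: 4 1-bromoheneicos-12-yne, via lithium dec-1-yn-1-ide 3 (not isolated)
Conditions: n-BuLi, THF, −78 °C; then added to 2 (3 equiv), DMPU, −20 °C → rt
Reagents that add atoms: none
Why: Acetylide alkylation: the lithium acetylide displaces one bromide of the primary dibromide by SN2, the threefold excess of 2 and the dipolar cosolvent favouring mono-substitution; no stereocentre is formed.

**Step 2**
Reactants: 5 1,4-dimethoxybenzene; 4 1-bromoheneicos-12-yne
Product: 7 2-(heneicos-12-yn-1-yl)-1,4-dimethoxybenzene, via (2,5-dimethoxyphenyl)lithium 6 (not isolated)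
Conditions: 5 (1.5 equiv), n-BuLi, TMEDA, THF, 0 °C; then 4, 0 °C → rt
Reagents that add atoms: none
Why: Directed ortho-lithiation of the bis(methyl ether) followed by SN2 alkylation of the aryllithium with the primary bromide joins ring and chain at what becomes C6–C1', the internal alkyne being inert to the aryllithium.

**Step 3**
Reactants: 7 2-(heneicos-12-yn-1-yl)-1,4-dimethoxybenzene
Product: 8 2-(heneicos-12-yn-1-yl)cyclohexa-2,5-diene-1,4-dione
Conditions: (NH4)2Ce(NO3)6 (2.5 equiv), MeCN–H2O, 0 °C
Reagents that add atoms: water, SMILES O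
Why: Oxidative demethylation of a 1,4-dimethoxyarene to the para-quinone by (NH4)2Ce(NO3)6 (two one-electron oxidations with ipso attack of water and loss of methanol) is a standard quinone synthesis that an isolated dialkylalkyne tolerates.

**Step 4**
Reactants: 8 2-(heneicos-12-yn-1-yl)cyclohexa-2,5-diene-1,4-dione; 9 cyclopenta-1,3-diene
Product: 10 (1R,4S,4aR,8aS)-6-(heneicos-12-yn-1-yl)-1,4,4a,8a-tetrahydro-1,4-methanonaphthalene-5,8-dione (endo adduct)
Conditions: (S)-tetrahydro-1-(2-methylphenyl)-3,3-diphenyl-1H,3H-pyrrolo[1,2-c][1,3,2]oxazaborole (20 mol%), HN(SO2CF3)2 (16 mol%), CH2Cl2, −78 °C, slow addition of 9 (2 equiv), Et3N quench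
Reagents that add atoms: none
Why: Boron of the triflimide-activated oxazaborolidinium ion binds the more basic C4 carbonyl oxygen (the one conjugated with, but not adjacent to, the alkyl-bearing C6) on the lone pair syn to C3–H, which lowers the LUMO of C2=C3 so that cyclopentadiene adds in a concerted, asynchronous [4+2] cycloaddition. The closest known reaction type is the chiral oxazaborolidinium-catalysed Diels–Alder reaction of unsymmetrical 1,4-benzoquinones with 1,3-dienes. The one new ring, the cyclohexene that completes the bicyclo[2.2.1]heptene, closes intermolecularly by suprafacial bonding of both diene termini (Ca to C2, Cd to C3) to one face of the quinone. Of the four new stereocentres, the cis ring fusion at C2/C3 follows from suprafacial addition to the cis alkene, the endo orientation of Ca and Cd relative to the ene-dione from the Alder endo rule reinforced by the Lewis acid, and the absolute sense of all four from the catalyst, whose aryl group covers one face of the bound C2=C3 so that the diene enters from the other. The step needs site selectivity for C2=C3, endo selectivity and enantioface selectivity; the chain on C6 deactivates and shields C5=C6, and the difference in basicity and hindrance between the two carbonyls, helped by slow addition of the diene at −78 °C to hold back the uncatalysed reaction, is what should secure a single binding mode.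

**Step 5**
Reactants: 10 endo adduct
Product: 11 (1R,4S,4aR,8S,8aS)-8-hydroxy-6-(heneicos-12-yn-1-yl)-1,4,4a,8a-tetrahydro-1,4-methanonaphthalen-5(8H)-one
Conditions: NaBH4 (1 equiv), CeCl3·7H2O, MeOH–CH2Cl2, −78 °C
Reagents that add atoms: none
Why: Luche 1,2-reduction: the cerium-activated borohydride should attack the C4 carbonyl, which is flanked by two CH groups, in preference to the C1 carbonyl shielded by the chain on C6, and it enters from the convex face (the face of H2 and H3), so that the new C4 hydroxyl (4S) lies on the concave face next to Cb=Cc.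

**Step 6**
Reactants: 11 hydroxy enone
Product: 12 cage bromo ether (11 with O4 bonded endo to Cc and bromine exo on Cb; enone C1(=O)–C6=C5 intact)
Conditions: NBS, CH2Cl2, 0 °C, dark
Reagents that add atoms: N-bromosuccinimide, SMILES O=C1CCC(=O)N1Br
Why: Bromoetherification (halocyclisation): NBS forms the bromonium ion on the exo face of the strained norbornene and the neighbouring C4 hydroxyl opens it at Cc from the endo face in a 5-exo closure, which fixes Cb (Br exo) and Cc (O endo) by anti addition and masks both the hydroxyl and the only alkene more nucleophilic than C5=C6.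

**Step 7**
Reactants: 12 cage bromo ether
Product: 13 cis-5,6-diol of 12 (both hydroxyls on the convex face, anti to O4)
Conditions: OsO4 (5 mol%), NMO (2 equiv), THF–t-BuOH–H2O, rt
Reagents that add atoms: OsO4, SMILES O=[Os](=O)(=O)=O (transfers both oxygen atoms and is replenished from N-methylmorpholine N-oxide, SMILES C[N+]1([O-])CCOCC1, and water, SMILES O)
Why: Catalytic OsO4/NMO syn-dihydroxylation: with the norbornene masked and the dialkylalkyne far less reactive, the enone alkene C5=C6 is osmylated suprafacially from the convex face, the cage ether blocking the other, which sets C5 (R) and C6 (R) with both hydroxyls cis to each other and trans to O4.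

**Step 8**
Reactants: 13 cage bromo ether diol
Product: 14 5,6-O-isopropylidene acetal of 13
Conditions: Me2C(OMe)2, PPTS (cat.), CH2Cl2, rt
Reagents that add atoms: 2,2-dimethoxypropane, SMILES COC(C)(C)OC
Why: Acid-catalysed acetal exchange closes the five-membered isopropylidene acetal on the cis-diol, which protects the tertiary α-ketol during zinc treatment and thermolysis; no stereocentre changes.

**Step 9**
Reactants: 14 alkynyl acetonide
Product: 15 (12'Z)-alkene analogue of 14
Conditions: H2 (1 atm), Pd/CaCO3 poisoned with Pb(OAc)2 (Lindlar catalyst), quinoline, EtOAc, rt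
Reagents that add atoms: none
Why: Lindlar semihydrogenation: syn addition of H2 on lead-poisoned palladium stops at the (Z)-alkene, while the ketone, the acetal and the secondary bromide are untouched and the norbornene alkene is still hidden in the bromo ether.

**Step 10**
Reactants: 15 (Z)-alkenyl cage bromo ether
Product: 16 tricyclic hydroxy ketone acetonide (Cb=Cc and the C4 hydroxyl restored; 5,6-O-isopropylidene; 12'Z chain)
Conditions: activated Zn dust, NH4Cl, MeOH–THF, reflux
Reagents that add atoms: none
Why: Zinc-mediated reductive β-elimination: zinc inserts into the Cb–Br bond and expels the β-alkoxide, which regenerates Cb=Cc and the C4 hydroxyl without affecting C4, C5, C6 or the (Z)-alkene.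

**Step 11**
Reactants: 16 tricyclic hydroxy ketone acetonide
Product: 17 (4S,5R,6R)-4-hydroxy-5,6-(isopropylidenedioxy)-6-[(12Z)-heneicos-12-en-1-yl]cyclohex-2-en-1-one
Conditions: Ph2O, 250 °C, argon stream, short heating
Reagents that add atoms: none
Why: Thermal retro-Diels–Alder reaction: concerted [4+2] cycloreversion releases volatile cyclopentadiene and the C2=C3 alkene, driven by entropy and by conjugation of the new alkene with the C1 carbonyl, and it leaves C4, C5 and C6 untouched.

**Step 12**
Reactants: 17 enone acetonide
Product: 18 (4S,5R,6R)-4,5,6-trihydroxy-6-[(12Z)-heneicos-12-en-1-yl]cyclohex-2-en-1-one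
Conditions: CF3CO2H–H2O (9:1), CH2Cl2, 0 °C
Reagents that add atoms: none
Why: Acid hydrolysis of the isopropylidene acetal in cold aqueous trifluoroacetic acid, the usual last step for trihydroxycyclohexenones of this kind, frees the 5,6-diol without touching the stereocentres, the enone or the (Z)-alkene.

**Compound list**

1 | dec-1-yne | C#CCCCCCCCC | starting material
2 | 1,11-dibromoundecane | BrCCCCCCCCCCCBr | starting material
3 | lithium dec-1-yn-1-ide | [Li]C#CCCCCCCCC | intermediate
4 | 1-bromoheneicos-12-yne | BrCCCCCCCCCCCC#CCCCCCCCC | intermediate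
5 | 1,4-dimethoxybenzene | COc1ccc(OC)cc1 | starting material
6 | (2,5-dimethoxyphenyl)lithium | [Li]c1cc(OC)ccc1OC | intermediate
7 | 2-(heneicos-12-yn-1-yl)-1,4-dimethoxybenzene | COc1ccc(OC)c(CCCCCCCCCCCC#CCCCCCCCC)c1 | intermediate
8 | 2-(heneicos-12-yn-1-yl)cyclohexa-2,5-diene-1,4-dione | O=C1C=CC(=O)C(CCCCCCCCCCCC#CCCCCCCCC)=C1 | intermediate
9 | cyclopenta-1,3-diene | C1=CCC=C1 | starting material
10 | (1R,4S,4aR,8aS)-6-(heneicos-12-yn-1-yl)-1,4,4a,8a-tetrahydro-1,4-methanonaphthalene-5,8-dione, endo adduct | O=C1C(CCCCCCCCCCCC#CCCCCCCCC)=CC(=O)[C@@H]2[C@H]1[C@@H]3C=C[C@H]2C3 | intermediate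
11 | (1R,4S,4aR,8S,8aS)-8-hydroxy-6-(heneicos-12-yn-1-yl)-1,4,4a,8a-tetrahydro-1,4-methanonaphthalen-5(8H)-one, hydroxyl on the concave face | O=C1C(CCCCCCCCCCCC#CCCCCCCCC)=C[C@@H](O)[C@@H]2[C@H]1[C@@H]3C=C[C@H]2C3 | intermediate
12 | cage bromo ether: 11 with O4 bonded endo to Cc and bromine exo on Cb, enone intact | O=C1C(CCCCCCCCCCCC#CCCCCCCCC)=C[C@H]2O[C@H]3[C@H](Br)[C@@H]4C[C@H]3[C@H]2[C@H]14 | intermediate
13 | cis-5,6-diol of 12, both hydroxyls on the convex face (syn to H2, H3 and H4, anti to O4) | O=C1[C@@](O)(CCCCCCCCCCCC#CCCCCCCCC)[C@H](O)[C@H]2O[C@H]3[C@H](Br)[C@@H]4C[C@H]3[C@H]2[C@H]14 | intermediate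
14 | 5,6-O-isopropylidene acetal of 13 | O=C1[C@]2(CCCCCCCCCCCC#CCCCCCCCC)OC(C)(C)O[C@@H]2[C@H]3O[C@H]4[C@H](Br)[C@@H]5C[C@H]4[C@H]3[C@H]15 | intermediate
15 | 14 with the C12'–C13' alkyne reduced to the (Z)-alkene | O=C1[C@]2(CCCCCCCCCCC/C=C\CCCCCCCC)OC(C)(C)O[C@@H]2[C@H]3O[C@H]4[C@H](Br)[C@@H]5C[C@H]4[C@H]3[C@H]15 | intermediate
16 | tricyclic hydroxy ketone acetonide: norbornene Cb=Cc and C4 hydroxyl restored, 5,6-O-isopropylidene, (12'Z)-chain | O=C1[C@]2(CCCCCCCCCCC/C=C\CCCCCCCC)OC(C)(C)O[C@@H]2[C@@H](O)[C@@H]3[C@H]1[C@@H]4C=C[C@H]3C4 | intermediate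
17 | (4S,5R,6R)-4-hydroxy-5,6-(isopropylidenedioxy)-6-[(12Z)-heneicos-12-en-1-yl]cyclohex-2-en-1-one | O=C1[C@]2(CCCCCCCCCCC/C=C\CCCCCCCC)OC(C)(C)O[C@@H]2[C@@H](O)C=C1 | intermediate
18 | (4S,5R,6R)-4,5,6-trihydroxy-6-[(12Z)-heneicos-12-en-1-yl]cyclohex-2-en-1-one | CCCCCCCC/C=C\CCCCCCCCCCC[C@]1(O)C(=O)C=C[C@H](O)[C@H]1O | target

**Count and risks**

Total step count: 12. Longest linear sequence: 12 steps (1 to 18; 5 and 9 enter as commercial partners).

The three steps most likely to fail are step 4, step 5 and step 11.

Step 4. What may go wrong: loss of enantiocontrol, because the Lewis acid can bind either quinone carbonyl and the two binding modes deliver the diene to opposite faces, or because the uncatalysed cycloaddition competes. The fallback replaces catalysis by resolution; it sets out from 8 and returns at 11. Cyclopentadiene is added to 8 without catalyst (CH2Cl2, 0 °C), which should give the endo adduct as the racemate, that is 10 together with its mirror image ent-10 F1. Luche reduction as in step 5 should then give the racemic alcohol, 11 together with ent-11 F2. Esterification with (S)-2-methoxy-2-phenylacetic acid (DCC, DMAP, CH2Cl2) converts the pair into two diastereomers, the (S)-2-methoxy-2-phenylacetate of 11 F3 and the (S)-2-methoxy-2-phenylacetate of ent-11 F4, to be separated by chromatography. Methanolysis of F3 (K2CO3, MeOH, 0 °C) returns 11.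

Step 5. What may go wrong: hydride delivery to the C1 carbonyl or to both carbonyls, giving the regioisomeric alcohol or the diol. The fallback lets only one carbonyl reach the reduction; it sets out from 7 and returns at 11. Anodic oxidation of 7 (Pt anode, KOH, MeOH, 0 °C) should give the quinone bis(dimethyl ketal) 1-(heneicos-12-yn-1-yl)-3,3,6,6-tetramethoxycyclohexa-1,4-diene F5. Brief treatment with aqueous acetic acid in acetone at 0 °C should hydrolyse the C4 ketal first, because its ionisation places positive charge on the alkyl-bearing C6, and leave 3-(heneicos-12-yn-1-yl)-4,4-dimethoxycyclohexa-2,5-dien-1-one F6 with C1 still masked. Cycloaddition with 9 under the conditions of step 4 should give the C1 dimethyl ketal of 10 F7, Luche reduction of its only carbonyl the C1 dimethyl ketal of 11 F8, and PPTS in wet acetone then unmasks C1 to give 11.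

Step 11. What may go wrong: thermal degradation that starts at the free C4 hydroxyl (dehydration toward an arene, hydrogen shift to a 1,4-dione) before or after cycloreversion. The fallback changes the protecting-group pattern so that no free hydroxyl is exposed to heat; it sets out from 16 and returns at 18. Silylation (TBSCl, imidazole, DMF, rt) should give the C4 tert-butyldimethylsilyl ether of 16 F9, thermolysis as in step 11 the C4 tert-butyldimethylsilyl ether of 17 F10, and CF3CO2H–H2O then removes silyl ether and acetonide together to give 18.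

**Further compounds**

F1 | step 4 | ent-10, (1S,4R,4aS,8aR)-6-(heneicos-12-yn-1-yl)-1,4,4a,8a-tetrahydro-1,4-methanonaphthalene-5,8-dione | O=C1C(CCCCCCCCCCCC#CCCCCCCCC)=CC(=O)[C@H]2[C@@H]1[C@H]3C=C[C@@H]2C3
F2 | step 4 | ent-11, (1S,4R,4aS,8R,8aR)-8-hydroxy-6-(heneicos-12-yn-1-yl)-1,4,4a,8a-tetrahydro-1,4-methanonaphthalen-5(8H)-one | O=C1C(CCCCCCCCCCCC#CCCCCCCCC)=C[C@H](O)[C@H]2[C@@H]1[C@H]3C=C[C@@H]2C3
F3 | step 4 | (S)-2-methoxy-2-phenylacetate of 11 | O=C1C(CCCCCCCCCCCC#CCCCCCCCC)=C[C@@H](OC(=O)[C@@H](OC)c4ccccc4)[C@@H]2[C@H]1[C@@H]3C=C[C@H]2C3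
F4 | step 4 | (S)-2-methoxy-2-phenylacetate of ent-11 | O=C1C(CCCCCCCCCCCC#CCCCCCCCC)=C[C@H](OC(=O)[C@@H](OC)c4ccccc4)[C@H]2[C@@H]1[C@H]3C=C[C@@H]2C3
F5 | step 5 | 1-(heneicos-12-yn-1-yl)-3,3,6,6-tetramethoxycyclohexa-1,4-diene | COC1(OC)C=CC(OC)(OC)C(CCCCCCCCCCCC#CCCCCCCCC)=C1
F6 | step 5 | 3-(heneicos-12-yn-1-yl)-4,4-dimethoxycyclohexa-2,5-dien-1-one | O=C1C=CC(OC)(OC)C(CCCCCCCCCCCC#CCCCCCCCC)=C1
F7 | step 5 | C1 dimethyl ketal of 10 | COC1(OC)C(CCCCCCCCCCCC#CCCCCCCCC)=CC(=O)[C@@H]2[C@H]1[C@@H]3C=C[C@H]2C3
F8 | step 5 | C1 dimethyl ketal of 11 | COC1(OC)C(CCCCCCCCCCCC#CCCCCCCCC)=C[C@@H](O)[C@@H]2[C@H]1[C@@H]3C=C[C@H]2C3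
F9 | step 11 | C4 tert-butyldimethylsilyl ether of 16 | O=C1[C@]2(CCCCCCCCCCC/C=C\CCCCCCCC)OC(C)(C)O[C@@H]2[C@@H](O[Si](C)(C)C(C)(C)C)[C@@H]3[C@H]1[C@@H]4C=C[C@H]3C4
F10 | step 11 | C4 tert-butyldimethylsilyl ether of 17 | O=C1[C@]2(CCCCCCCCCCC/C=C\CCCCCCCC)OC(C)(C)O[C@@H]2[C@@H](O[Si](C)(C)C(C)(C)C)C=C1
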